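## Retrosynthetic overview

1. C11–C12 is cut by a Suzuki coupling of east vinyl iodide **22** (C1–C11) with west vinyl boronate **43** (C12–C24); the C8 ketone and the lactone carbonyl are unveiled together by a penultimate oxidation, then global desilylation.
2. East: C8–C9 comes from a Marshall allenylzinc addition (sets C9; its 2‑alkyne becomes the (E)-vinyl iodide), C3–C4 from an sp3–sp2 Negishi coupling, and the all‑syn C5–C7 triad from lipase desymmetrisation of a meso diol.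
3. West: C17–C18 comes from hydrozirconation/Negishi coupling of a lactol alkyne with a (Z)-iodoalkene (Zhao olefination); C15 comes from lipase desymmetrisation of 2‑methylpropane‑1,3‑diol.
4. Ring order: the only ring (the dihydropyran) is formed first in the west branch by a Cr(III)-catalysed asymmetric hetero‑Diels–Alder reaction and is carried as its methyl lactol acetal until the penultimate step.

Assumptions (one line each):
- The lipase acetylates the CH2OH on the (R)-centre of meso diol **5**, by analogy with its pro‑S preference on 2‑methylpropane‑1,3‑diol; if the antipodal monoacetate forms, lipase hydrolysis of the meso diacetate gives **6**.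
- The Marshall addition proceeds with net inversion at the propargylic carbon (anti‑SN2′ palladation, cyclic SE2′ addition).
- The anomeric centre and the C8 carbinol are temporary stereocentres; their configuration is inconsequential.

Numbering in names of late intermediates follows kazusamycin (C1 acid to C24 lactone carbonyl). TBS = tert‑butyldimethylsilyl.

## Part A – East fragment (C1–C11)

**Step 1**
Reactants: **1** methacrolein; **2** isopropenylmagnesium bromide
Product: **3** 2,4‑dimethylpenta‑1,4‑dien‑3‑ol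
Conditions: THF, 0 °C
Reagents that add atoms: none
Why: Grignard 1,2‑addition to the enal gives the achiral bis‑allylic alcohol.

**Step 2**
Reactants: **3**
Product: **4** tert‑butyl[(2,4‑dimethylpenta‑1,4‑dien‑3‑yl)oxy]dimethylsilane
Conditions: TBSOTf, 2,6‑lutidine, CH2Cl2, –78 → 0 °C
Reagents that add atoms: TBSOTf, CC(C)(C)[Si](C)(C)OS(=O)(=O)C(F)(F)F
Why: Silylation; the TBS ether is the group that makes the next hydroboration syn‑selective and it lasts to the final step.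

**Step 3**
Reactants: **4**
Product: **5** meso‑(2R,3r,4S)‑3‑(TBSO)‑2,4‑dimethylpentane‑1,5‑diol (syn,syn)
Conditions: catecholborane (5 equiv), RhCl(PPh3)3 (4 mol%), THF, rt; then NaOH, H2O2, 0 °C; chromatography
Reagents that add atoms: hydrogen peroxide, OO (catecholborane supplies only H)
Why: Rh‑catalysed hydroboration of 1,1‑disubstituted allylic silyl ethers is syn‑selective at each alkene, so double hydroboration gives mainly the achiral syn,syn diol (relative configuration of C5–C7), separable from the minor unsymmetrical isomer.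

**Step 4**
Reactants: **5**
Product: **6** (2R,3R,4S)‑3‑(TBSO)‑5‑hydroxy‑2,4‑dimethylpentyl acetate
Conditions: lipase (Pseudomonas fluorescens lipase, Amano AK; a serine hydrolase, EC 3.1.1.3), vinyl acetate, TBME, rt
Reagents that add atoms: vinyl acetate, CC(=O)OC=C
Why: Lipase‑catalysed enantiotopic‑group‑selective transesterification (desymmetrisation) of the meso diol fixes the absolute configuration of C5, C6 and C7 in one step.

**Step 5**
Reactants: **6**
Product: **7** (2R,3S,4R)‑3‑(TBSO)‑5‑iodo‑2,4‑dimethylpentyl acetate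
Conditions: I2, PPh3, imidazole, CH2Cl2, 0 °C → rt
Reagents that add atoms: iodine, II
Why: Appel‑type iodination of the free primary alcohol; acetate and TBS ether are untouched.

**Step 6**
Reactants: **8** methyl acetoacetate
Product: **9** methyl (E)‑3‑{[(trifluoromethyl)sulfonyl]oxy}but‑2‑enoate
Conditions: Tf2O, aq. Me4NOH, hexanes, 5 °C
Reagents that add atoms: triflic anhydride, O=S(=O)(OS(=O)(=O)C(F)(F)F)C(F)(F)F
Why: O‑triflation of the non‑chelated tetramethylammonium enolate gives the (E)-enol triflate, which fixes the 2E geometry.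

**Step 7**
Reactants: **7**; **9**
Product: **10** methyl (2E,5S,6R,7R)‑8‑acetoxy‑6‑(TBSO)‑3,5,7‑trimethyloct‑2‑enoate
Conditions: Zn dust (BrCH2CH2Br/TMSCl‑activated), LiCl, THF, 40 °C; then **9**, Pd(PPh3)4 (5 mol%), THF, rt → 50 °C
Reagents that add atoms: none
Why: Zinc insertion followed by sp3–sp2 Negishi coupling forms C3–C4 with retention of the enol triflate geometry; the alkylzinc tolerates acetate and silyl ether.

**Step 8**
Reactants: **10**
Product: **11** methyl (2E,5S,6R,7R)‑6‑(TBSO)‑8‑hydroxy‑3,5,7‑trimethyloct‑2‑enoate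
Conditions: K2CO3 (0.5 equiv), MeOH, 0 °C
Reagents that add atoms: none
Why: Mild methanolysis removes the primary acetate; exchange at the methyl ester is degenerate.

**Step 9**
Reactants: **11**
Product: **12** methyl (2E,5S,6R,7S)‑6‑(TBSO)‑3,5,7‑trimethyl‑8‑oxooct‑2‑enoate
Conditions: Dess–Martin periodinane, NaHCO3, CH2Cl2, 0 °C → rt; used at once
Reagents that add atoms: none
Why: Buffered Dess–Martin oxidation gives the α‑methyl aldehyde without epimerising C7.

**Step 10**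
Reactants: **13** (tert‑butyldimethylsilyloxy)acetaldehyde; **14** 1‑propynylmagnesium bromide
Product: **15** rac‑1‑(TBSO)pent‑3‑yn‑2‑ol
Conditions: THF, –78 → 0 °C
Reagents that add atoms: none
Why: Grignard addition to the aldehyde.

**Step 11**
Reactants: **15**
Product: **16** 1‑(TBSO)pent‑3‑yn‑2‑one
Conditions: Dess–Martin periodinane, CH2Cl2, rt
Reagents that add atoms: none
Why: Oxidation of the propargylic alcohol to the ynone.

**Step 12**
Reactants: **16**
Product: **17** (R)‑1‑(TBSO)pent‑3‑yn‑2‑ol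
Conditions: Ru[(S,S)‑TsDPEN](p‑cymene) (1 mol%), i‑PrOH, rt
Reagents that add atoms: none
Why: Noyori–Ikariya asymmetric transfer hydrogenation of an ynone, with the alkynyl group as the π‑directing substituent, gives the carbinol in high ee (the label is R because CH2OTBS outranks the alkyne).

**Step 13**
Reactants: **17**
Product: **18** (R)‑1‑(TBSO)pent‑3‑yn‑2‑yl methanesulfonate
Conditions: MsCl, Et3N, CH2Cl2, –78 °C; used crude
Reagents that add atoms: methanesulfonyl chloride, CS(=O)(=O)Cl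
Why: Mesylation with retention gives the propargylic electrophile for the Marshall reaction.

**Step 14**
Reactants: **12**; **18**
Product: **19** methyl (2E,5S,6R,7R,8R,9S)‑6‑(TBSO)‑9‑[(TBSO)methyl]‑8‑hydroxy‑3,5,7‑trimethyldodec‑2‑en‑10‑ynoate
Conditions: Pd(OAc)2 (5 mol%), PPh3 (5 mol%), Et2Zn (3 equiv), THF, –78 → –20 °C
Reagents that add atoms: none
Why: Marshall propargylation: Pd(0) anti‑SN2′ displacement gives a chiral allenylzinc that adds through a cyclic SE2′ transition state, so C9 (S) is set by the reagent; the anti (8R) carbinol is major and any C8 epimer converges at step 36.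

**Step 15**
Reactants: **19**
Product: **20** methyl (2E,5S,6R,7S,8R,9S)‑6‑(TBSO)‑9‑[(TBSO)methyl]‑3,5,7‑trimethyl‑8‑[(trimethylsilyl)oxy]dodec‑2‑en‑10‑ynoate
Conditions: TMSOTf, Et3N, CH2Cl2, –78 °C
Reagents that add atoms: TMSOTf, C[Si](C)(C)OS(=O)(=O)C(F)(F)F
Why: Temporary silylation prevents alkoxide‑directed (proximal) hydrozirconation in the next step.

**Step 16**
Reactants: **20**
Product: **21** methyl (2E,5S,6R,7S,8R,9S,10E)‑6‑(TBSO)‑9‑[(TBSO)methyl]‑11‑iodo‑3,5,7‑trimethyl‑8‑[(trimethylsilyl)oxy]dodeca‑2,10‑dienoate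
Conditions: Cp2Zr(H)Cl (3 equiv), THF, 45 °C; then I2, THF, –20 °C
Reagents that add atoms: iodine, II
Why: Syn hydrozirconation equilibrates zirconium to the less hindered methyl‑bearing carbon of the α‑branched 2‑alkyne, and iodinolysis with retention gives the (E)-vinyl iodide.

**Step 17**
Reactants: **21**
Product: **22** (2E,5S,6R,7R,8R,9S,10E)‑6‑(TBSO)‑9‑[(TBSO)methyl]‑8‑hydroxy‑11‑iodo‑3,5,7‑trimethyldodeca‑2,10‑dienoic acid
Conditions: LiOH·H2O, THF/MeOH/H2O (3:1:1), 40 °C; NaH2PO4 to pH 4–5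
Reagents that add atoms: water, O
Why: Saponification (which also cleaves the TMS ether) is done now, while no base‑sensitive ketone or lactone is present; TBS ethers and the vinyl iodide survive.

## Part B – West fragment (C12–C24)

**Step 18**
Reactants: **23** 2‑methylpropane‑1,3‑diol
Product: **24** (S)‑3‑hydroxy‑2‑methylpropyl acetate
Conditions: lipase (Burkholderia cepacia lipase, Amano PS; EC 3.1.1.3), vinyl acetate, rt, run to about 15–20% diacetate
Reagents that add atoms: vinyl acetate, CC(=O)OC=C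
Why: Lipase desymmetrisation of the prochiral diol sets the future C15; slight over‑acylation removes the minor enantiomer and raises ee to ≥98%.

**Step 19**
Reactants: **24**
Product: **25** (R)‑3‑(TBSO)‑2‑methylpropyl acetate
Conditions: TBSCl, imidazole, DMF, 0 °C
Reagents that add atoms: TBSCl, CC(C)(C)[Si](C)(C)Cl
Why: Silylation of the free arm under non‑basic conditions, so no acyl migration occurs.

**Step 20**
Reactants: **25**
Product: **26** (R)‑3‑(TBSO)‑2‑methylpropan‑1‑ol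
Conditions: DIBAL‑H, CH2Cl2, –78 °C
Reagents that add atoms: none
Why: Reductive deacetylation at low temperature avoids the base‑mediated 1,3‑silyl migration that would racemise this compound.

**Step 21**
Reactants: **26**
Product: **27** (S)‑3‑(TBSO)‑2‑methylpropyl trifluoromethanesulfonate
Conditions: Tf2O, 2,6‑lutidine, CH2Cl2, –78 °C; used crude
Reagents that add atoms: triflic anhydride, O=S(=O)(OS(=O)(=O)C(F)(F)F)C(F)(F)F
Why: Activation of the β‑branched primary alcohol for SN2 displacement.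

**Step 22**
Reactants: **27**; **28** ethynyltrimethylsilane
Product: **29** (R)‑tert‑butyldimethyl{[2‑methyl‑5‑(trimethylsilyl)pent‑4‑yn‑1‑yl]oxy}silane
Conditions: **28**, n‑BuLi, THF, –78 °C; then **27**, HMPA, –78 → –20 °C
Reagents that add atoms: none
Why: SN2 displacement of the primary triflate by the lithium acetylide forms C13–C14 without touching the stereocentre.

**Step 23**
Reactants: **29**
Product: **30** (R)‑2‑methyl‑5‑(trimethylsilyl)pent‑4‑yn‑1‑ol
Conditions: CSA (10 mol%), MeOH/CH2Cl2, 0 °C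
Reagents that add atoms: none
Why: Acidic methanolysis removes the primary TBS ether while the C‑silyl alkyne is acid‑stable.

**Step 24**
Reactants: **30**
Product: **31** (R)‑2‑methyl‑5‑(trimethylsilyl)pent‑4‑ynal
Conditions: Dess–Martin periodinane, NaHCO3, CH2Cl2, 0 °C; used at once
Reagents that add atoms: none
Why: Non‑epimerising oxidation to the α‑methyl aldehyde.

**Step 25**
Reactants: **31**; **32** propyltriphenylphosphonium bromide
Product: **33** [(4R,5Z)‑6‑iodo‑4‑methyloct‑5‑en‑1‑yn‑1‑yl]trimethylsilane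
Conditions: **32**, n‑BuLi, THF; I2, –78 °C; NaHMDS, –20 °C; then **31**, –78 °C → rt
Reagents that add atoms: iodine, II
Why: Stork–Zhao α‑iodo Wittig olefination is Z‑selective (iodine cis to the chain), giving the geometry that becomes the 16Z ethyl‑substituted alkene.

**Step 26**
Reactants: **34** (E)‑pent‑2‑enal
Product: **35** (E)‑1,1‑dimethoxypent‑2‑ene
Conditions: HC(OMe)3, MeOH, NH4NO3 (cat.), rt
Reagents that add atoms: trimethyl orthoformate, COC(OC)OC
Why: Mild acetalisation of the enal.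

**Step 27**
Reactants: **35**
Product: **36** (1E,3E)‑1‑methoxypenta‑1,3‑diene
Conditions: TMSOTf, i‑Pr2NEt, CH2Cl2, –20 °C → rt; distil
Reagents that add atoms: none
Why: Gassman‑type 1,4‑elimination of methanol (γ‑deprotonation of the vinylogous oxocarbenium ion) gives the dienyl ether; only the (E,E) isomer can react in the next step.

**Step 28**
Reactants: **37** ethynyltriethylsilane
Product: **38** 3‑(triethylsilyl)prop‑2‑ynal
Conditions: n‑BuLi, THF, –78 °C; DMF; inverse quench into aq. KH2PO4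
Reagents that add atoms: DMF, CN(C)C=O
Why: Formylation of the lithium acetylide.

**Step 29**
Reactants: **36**; **38**
Product: **39** (2S,5S,6R)‑2‑methoxy‑5‑methyl‑6‑[(triethylsilyl)ethynyl]‑5,6‑dihydro‑2H‑pyran
Conditions: (1R,2S)‑Jacobsen tridentate Schiff‑base Cr(III)Cl catalyst (3 mol%), 4 Å MS, neat, rt
Reagents that add atoms: none
Why: Catalytic asymmetric hetero‑Diels–Alder reaction; the endo transition state with the (E,E)-diene gives the all‑cis adduct, forming the ring and setting C20 and C21 (this catalyst antipode gives 2S,6R adducts with 1‑alkoxydienes).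

**Step 30**
Reactants: **39**
Product: **40** (2S,5S,6R)‑6‑ethynyl‑2‑methoxy‑5‑methyl‑5,6‑dihydro‑2H‑pyran
Conditions: TBAF, THF, 0 °C
Reagents that add atoms: none
Why: Fluoride protodesilylation of the alkynylsilane; the acetal is stable to these conditions.

**Step 31**
Reactants: **40**; **33**
Product: **41** (2S,5S,6S)‑6‑[(1E,3Z,5R)‑3‑ethyl‑5‑methyl‑8‑(trimethylsilyl)octa‑1,3‑dien‑7‑yn‑1‑yl]‑2‑methoxy‑5‑methyl‑5,6‑dihydro‑2H‑pyran
Conditions: **40**, Cp2Zr(H)Cl, THF, rt; ZnCl2; then **33**, Pd(PPh3)4 (5 mol%), rt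
Reagents that add atoms: none
Why: Syn hydrozirconation gives the (E)-alkenyl metal, and Zr→Zn Negishi coupling with the hindered (Z)-iodide is stereoretentive, forming C17–C18 and the (16Z,18E)-diene.

**Step 32**
Reactants: **41**
Product: **42** (2S,5S,6S)‑6‑[(1E,3Z,5R)‑3‑ethyl‑5‑methylocta‑1,3‑dien‑7‑yn‑1‑yl]‑2‑methoxy‑5‑methyl‑5,6‑dihydro‑2H‑pyran
Conditions: K2CO3, MeOH, rt
Reagents that add atoms: none
Why: Protodesilylation of the TMS‑alkyne; the acetal and diene are base‑stable.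

**Step 33**
Reactants: **42**
Product: **43** 2‑{(1E,4R,5Z,7E)‑6‑ethyl‑8‑[(2S,3S,6S)‑6‑methoxy‑3‑methyl‑3,6‑dihydro‑2H‑pyran‑2‑yl]‑4‑methylocta‑1,5,7‑trien‑1‑yl}‑4,4,5,5‑tetramethyl‑1,3,2‑dioxaborolane
Conditions: pinacolborane, Cp2Zr(H)Cl (10 mol%), Et3N (10 mol%), CH2Cl2, 40 °C
Reagents that add atoms: pinacolborane, CC1(C)OBOC1(C)C
Why: Zr‑catalysed syn hydroboration is selective for the terminal alkyne over the substituted alkenes and gives the (E)-alkenyl boronate.

## Part C – Union and endgame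

**Step 34**
Reactants: **22**; **43**
Product: **44** (2E,5S,6R,7R,8R,9S,10E,12E,15R,16Z,18E)‑6‑(TBSO)‑9‑[(TBSO)methyl]‑17‑ethyl‑8‑hydroxy‑19‑[(2S,3S,6S)‑6‑methoxy‑3‑methyl‑3,6‑dihydro‑2H‑pyran‑2‑yl]‑3,5,7,11,15‑pentamethylnonadeca‑2,10,12,16,18‑pentaenoic acid
Conditions: Pd(PPh3)4 (10 mol%), TlOEt (4 equiv), THF/H2O (3:1), rt
Reagents that add atoms: none
Why: Suzuki–Miyaura coupling is stereoretentive at both partners, forming C11–C12 and the (10E,12E)-diene; the free OH and carboxylate are tolerated.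

**Step 35**
Reactants: **44**
Product: **45** the corresponding C24 lactol (6‑hydroxy‑3,6‑dihydro‑2H‑pyran, anomeric mixture)
Conditions: PPTS, acetone/H2O (4:1), rt
Reagents that add atoms: water, O
Why: Mild hydrolysis of the allylic methyl acetal; TBS ethers are unaffected.

**Step 36**
Reactants: **45**
Product: **46** 6‑O,9‑CH2O‑bis‑TBS kazusamycin A: (2E,5S,6R,7S,9S,10E,12E,15R,16Z,18E)‑6‑(TBSO)‑9‑[(TBSO)methyl]‑17‑ethyl‑3,5,7,11,15‑pentamethyl‑19‑[(2S,3S)‑3‑methyl‑6‑oxo‑3,6‑dihydro‑2H‑pyran‑2‑yl]‑8‑oxononadeca‑2,10,12,16,18‑pentaenoic acid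
Conditions: Dess–Martin periodinane (4 equiv), NaHCO3, CH2Cl2, 0 °C → rt
Reagents that add atoms: none
Why: One Dess–Martin oxidation converts the lactol to the unsaturated δ‑lactone and the C8 carbinol to the ketone under near‑neutral conditions that do not epimerise C7 or C9.

**Step 37**
Reactants: **46**
Product: **47** kazusamycin A
Conditions: HF·pyridine, pyridine, THF, 0 °C → rt
Reagents that add atoms: none
Why: Buffered acidic fluoride desilylation frees the C6 and C9‑CH2 hydroxyls without retro‑aldol, β‑elimination or lactone opening.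

## Compound list

1 | methacrolein | CC(=C)C=O | starting material
2 | isopropenylmagnesium bromide | CC(=C)[Mg]Br | starting material
3 | 2,4‑dimethylpenta‑1,4‑dien‑3‑ol | C=C(C)C(O)C(C)=C | intermediate
4 | tert‑butyl[(2,4‑dimethylpenta‑1,4‑dien‑3‑yl)oxy]dimethylsilane | C=C(C)C(O[Si](C)(C)C(C)(C)C)C(C)=C | intermediate
5 | meso‑(2R,3r,4S)‑3‑(TBSO)‑2,4‑dimethylpentane‑1,5‑diol | OC[C@@H](C)[C@H](O[Si](C)(C)C(C)(C)C)[C@@H](C)CO | intermediate
6 | (2R,3R,4S)‑3‑(TBSO)‑5‑hydroxy‑2,4‑dimethylpentyl acetate | CC(=O)OC[C@@H](C)[C@H](O[Si](C)(C)C(C)(C)C)[C@@H](C)CO | intermediate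
7 | (2R,3S,4R)‑3‑(TBSO)‑5‑iodo‑2,4‑dimethylpentyl acetate | CC(=O)OC[C@@H](C)[C@H](O[Si](C)(C)C(C)(C)C)[C@@H](C)CI | intermediate
8 | methyl acetoacetate | COC(=O)CC(C)=O | starting material
9 | methyl (E)‑3‑(triflyloxy)but‑2‑enoate | COC(=O)/C=C(\C)OS(=O)(=O)C(F)(F)F | intermediate
10 | methyl (2E,5S,6R,7R)‑8‑acetoxy‑6‑(TBSO)‑3,5,7‑trimethyloct‑2‑enoate | CC(=O)OC[C@@H](C)[C@H](O[Si](C)(C)C(C)(C)C)[C@@H](C)C/C(C)=C/C(=O)OC | intermediate
11 | methyl (2E,5S,6R,7R)‑6‑(TBSO)‑8‑hydroxy‑3,5,7‑trimethyloct‑2‑enoate | OC[C@@H](C)[C@H](O[Si](C)(C)C(C)(C)C)[C@@H](C)C/C(C)=C/C(=O)OC | intermediate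
12 | methyl (2E,5S,6R,7S)‑6‑(TBSO)‑3,5,7‑trimethyl‑8‑oxooct‑2‑enoate | O=C[C@@H](C)[C@H](O[Si](C)(C)C(C)(C)C)[C@@H](C)C/C(C)=C/C(=O)OC | intermediate
13 | (tert‑butyldimethylsilyloxy)acetaldehyde | O=CCO[Si](C)(C)C(C)(C)C | starting material
14 | 1‑propynylmagnesium bromide | CC#C[Mg]Br | starting material
15 | rac‑1‑(TBSO)pent‑3‑yn‑2‑ol | CC#CC(O)CO[Si](C)(C)C(C)(C)C | intermediate
16 | 1‑(TBSO)pent‑3‑yn‑2‑one | CC#CC(=O)CO[Si](C)(C)C(C)(C)C | intermediate
17 | (R)‑1‑(TBSO)pent‑3‑yn‑2‑ol | CC#C[C@@H](O)CO[Si](C)(C)C(C)(C)C | intermediate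
18 | (R)‑1‑(TBSO)pent‑3‑yn‑2‑yl methanesulfonate | CC#C[C@@H](OS(C)(=O)=O)CO[Si](C)(C)C(C)(C)C | intermediate
19 | methyl (2E,5S,6R,7R,8R,9S)‑6‑(TBSO)‑9‑[(TBSO)methyl]‑8‑hydroxy‑3,5,7‑trimethyldodec‑2‑en‑10‑ynoate | CC#C[C@@H](CO[Si](C)(C)C(C)(C)C)[C@@H](O)[C@@H](C)[C@H](O[Si](C)(C)C(C)(C)C)[C@@H](C)C/C(C)=C/C(=O)OC | intermediate
20 | 8‑O‑TMS ether of 19 (2E,5S,6R,7S,8R,9S) | CC#C[C@@H](CO[Si](C)(C)C(C)(C)C)[C@@H](O[Si](C)(C)C)[C@@H](C)[C@H](O[Si](C)(C)C(C)(C)C)[C@@H](C)C/C(C)=C/C(=O)OC | intermediate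
21 | methyl (2E,5S,6R,7S,8R,9S,10E)‑6‑(TBSO)‑9‑[(TBSO)methyl]‑11‑iodo‑3,5,7‑trimethyl‑8‑(TMSO)dodeca‑2,10‑dienoate | I/C(C)=C/[C@@H](CO[Si](C)(C)C(C)(C)C)[C@@H](O[Si](C)(C)C)[C@@H](C)[C@H](O[Si](C)(C)C(C)(C)C)[C@@H](C)C/C(C)=C/C(=O)OC | intermediate
22 | (2E,5S,6R,7R,8R,9S,10E)‑6‑(TBSO)‑9‑[(TBSO)methyl]‑8‑hydroxy‑11‑iodo‑3,5,7‑trimethyldodeca‑2,10‑dienoic acid | I/C(C)=C/[C@@H](CO[Si](C)(C)C(C)(C)C)[C@@H](O)[C@@H](C)[C@H](O[Si](C)(C)C(C)(C)C)[C@@H](C)C/C(C)=C/C(=O)O | intermediate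
23 | 2‑methylpropane‑1,3‑diol | CC(CO)CO | starting material
24 | (S)‑3‑hydroxy‑2‑methylpropyl acetate | C[C@@H](CO)COC(C)=O | intermediate
25 | (R)‑3‑(TBSO)‑2‑methylpropyl acetate | C[C@@H](CO[Si](C)(C)C(C)(C)C)COC(C)=O | intermediate
26 | (R)‑3‑(TBSO)‑2‑methylpropan‑1‑ol | C[C@@H](CO[Si](C)(C)C(C)(C)C)CO | intermediate
27 | (S)‑3‑(TBSO)‑2‑methylpropyl triflate | C[C@@H](CO[Si](C)(C)C(C)(C)C)COS(=O)(=O)C(F)(F)F | intermediate
28 | ethynyltrimethylsilane | C#C[Si](C)(C)C | starting material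
29 | (R)‑tert‑butyldimethyl{[2‑methyl‑5‑(trimethylsilyl)pent‑4‑yn‑1‑yl]oxy}silane | C[C@@H](CO[Si](C)(C)C(C)(C)C)CC#C[Si](C)(C)C | intermediate
30 | (R)‑2‑methyl‑5‑(trimethylsilyl)pent‑4‑yn‑1‑ol | C[C@@H](CO)CC#C[Si](C)(C)C | intermediate
31 | (R)‑2‑methyl‑5‑(trimethylsilyl)pent‑4‑ynal | O=C[C@H](C)CC#C[Si](C)(C)C | intermediate
32 | propyltriphenylphosphonium bromide | CCC[P+](c1ccccc1)(c1ccccc1)c1ccccc1.[Br-] | starting material
33 | [(4R,5Z)‑6‑iodo‑4‑methyloct‑5‑en‑1‑yn‑1‑yl]trimethylsilane | CC/C(I)=C/[C@H](C)CC#C[Si](C)(C)C | intermediate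
34 | (E)‑pent‑2‑enal | CC/C=C/C=O | starting material
35 | (E)‑1,1‑dimethoxypent‑2‑ene | CC/C=C/C(OC)OC | intermediate
36 | (1E,3E)‑1‑methoxypenta‑1,3‑diene | CO/C=C/C=C/C | intermediate
37 | ethynyltriethylsilane | CC[Si](CC)(CC)C#C | starting material
38 | 3‑(triethylsilyl)prop‑2‑ynal | CC[Si](CC)(CC)C#CC=O | intermediate
39 | (2S,5S,6R)‑2‑methoxy‑5‑methyl‑6‑[(triethylsilyl)ethynyl]‑5,6‑dihydro‑2H‑pyran | CO[C@@H]1C=C[C@H](C)[C@H](C#C[Si](CC)(CC)CC)O1 | intermediate
40 | (2S,5S,6R)‑6‑ethynyl‑2‑methoxy‑5‑methyl‑5,6‑dihydro‑2H‑pyran | CO[C@@H]1C=C[C@H](C)[C@H](C#C)O1 | intermediate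
41 | (2S,5S,6S)‑6‑[(1E,3Z,5R)‑3‑ethyl‑5‑methyl‑8‑(trimethylsilyl)octa‑1,3‑dien‑7‑yn‑1‑yl]‑2‑methoxy‑5‑methyl‑5,6‑dihydro‑2H‑pyran | CCC(=C/[C@H](C)CC#C[Si](C)(C)C)/C=C/[C@@H]1O[C@H](OC)C=C[C@@H]1C | intermediate
42 | (2S,5S,6S)‑6‑[(1E,3Z,5R)‑3‑ethyl‑5‑methylocta‑1,3‑dien‑7‑yn‑1‑yl]‑2‑methoxy‑5‑methyl‑5,6‑dihydro‑2H‑pyran | CCC(=C/[C@H](C)CC#C)/C=C/[C@@H]1O[C@H](OC)C=C[C@@H]1C | intermediate
43 | 2‑{(1E,4R,5Z,7E)‑6‑ethyl‑8‑[(2S,3S,6S)‑6‑methoxy‑3‑methyl‑3,6‑dihydro‑2H‑pyran‑2‑yl]‑4‑methylocta‑1,5,7‑trien‑1‑yl}‑4,4,5,5‑tetramethyl‑1,3,2‑dioxaborolane | CCC(=C/[C@H](C)C/C=C/B2OC(C)(C)C(C)(C)O2)/C=C/[C@@H]1O[C@H](OC)C=C[C@@H]1C | intermediate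
44 | coupled seco acid (8R carbinol, bis‑TBS, methyl lactol acetal; full name in step 34) | CCC(=C/[C@H](C)C/C=C/C(C)=C/[C@@H](CO[Si](C)(C)C(C)(C)C)[C@@H](O)[C@@H](C)[C@H](O[Si](C)(C)C(C)(C)C)[C@@H](C)C/C(C)=C/C(=O)O)/C=C/[C@@H]1O[C@H](OC)C=C[C@@H]1C | intermediate
45 | C24 lactol of 44 (anomeric mixture) | CCC(=C/[C@H](C)C/C=C/C(C)=C/[C@@H](CO[Si](C)(C)C(C)(C)C)[C@@H](O)[C@@H](C)[C@H](O[Si](C)(C)C(C)(C)C)[C@@H](C)C/C(C)=C/C(=O)O)/C=C/[C@@H]1OC(O)C=C[C@@H]1C | intermediate
46 | 6‑O,9‑CH2O‑bis‑TBS kazusamycin A | CCC(=C/[C@H](C)C/C=C/C(C)=C/[C@@H](CO[Si](C)(C)C(C)(C)C)C(=O)[C@@H](C)[C@H](O[Si](C)(C)C(C)(C)C)[C@@H](C)C/C(C)=C/C(=O)O)/C=C/[C@@H]1OC(=O)C=C[C@@H]1C | intermediate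
47 | kazusamycin A, (2E,5S,6R,7S,9S,10E,12E,15R,16Z,18E)‑17‑ethyl‑6‑hydroxy‑9‑(hydroxymethyl)‑3,5,7,11,15‑pentamethyl‑19‑[(2S,3S)‑3‑methyl‑6‑oxo‑3,6‑dihydro‑2H‑pyran‑2‑yl]‑8‑oxononadeca‑2,10,12,16,18‑pentaenoic acid | CCC(=C/[C@H](C)C/C=C/C(C)=C/[C@@H](CO)C(=O)[C@@H](C)[C@H](O)[C@@H](C)C/C(C)=C/C(=O)O)/C=C/[C@@H]1OC(=O)C=C[C@@H]1C | target

## Summary

Total step count: 37.

Longest linear sequence: 16 steps (1–5, 7–9, 14–17, 34–37). The west branch is 15 steps (18–25, 31–37).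

Three steps most likely to fail, each with a fallback that changes the approach:

1. **Step 14 (Marshall allenylzinc addition).** The mesylate is an untested internal‑alkyne, CH2OTBS‑bearing reagent, and the anti adduct is mismatched with the aldehyde's Felkin bias. Fallback: homologate the C8 aldehyde to the (E)-allylic alcohol (Wittig, then reduction), apply Sharpless asymmetric epoxidation, and open the epoxy alcohol at C9 with the alkenyl cuprate from (E)‑3‑iodo‑2‑methylallyl silyl ether; the halves are then joined at C12=C13 by Julia–Kocienski olefination instead of at C11–C12.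

2. **Step 16 (hydrozirconation/iodination).** Regiocontrol on the hindered 2‑alkyne and survival of the methyl enoate under excess Schwartz reagent are both uncertain. Fallback: reverse the coupling polarity, using Pd‑catalysed hydrostannation of **20** to the C11 vinylstannane and a Stille coupling with the (E)-C12 vinyl iodide made from **42** by hydrozirconation/iodination.

3. **Step 25 (Zhao α‑iodo Wittig).** Yield and Z:E ratio are typically moderate, and the α‑methyl aldehyde can epimerise. Fallback: convert **31** to the 1,1‑dibromoalkene (CBr4/PPh3), then use Pd‑catalysed trans‑selective mono‑ethylation (Et2Zn, Pd(DPEphos)Cl2) to reach the (Z)-2‑bromoalkene, which enters the same Negishi union at step 31.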